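Numbering from the carboxyl carbon (C1), the plan rests on opening the 1,2-dioxolane (O1, O2, C3, C4, C5) at its C5–O bond and reading the C5 methyl group and that C–O bond as the two outcomes of one exocyclic CH2 on C5. In a single operation a cobalt hydride should deliver a hydrogen atom to this methylidene, the oxidised tertiary C5 centre should be captured by a silylperoxy oxygen held on C3, and ring and C5 stereocentre form together. The substrate is an acyclic (3S,7R) tertiary triethylsilyl peroxide bearing an acetoxyethyl arm on C3, the C5 methylidene and a silyl-protected C14 alcohol; C3 stems from a Sharpless epoxide through an oxetane, C7 from (R)-citronellal.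

Key step: step 15

Remarks on the chemistry:
- Target-chain numbering (C1 = carboxyl carbon, C14 = first diene carbon) is used in the Why lines; the target is (3S,5R,7R).
- The C1 oxygen is carried through the key step as an acetate. An alcohol or silyl ether oxygen on C1 could close a six-membered oxane (O, C1, C2, C3, C4, C5) on the same C5 electrophile, whereas an ester oxygen is a poor nucleophile.
- Assumption: the silylated propargylic bromide 9 serves as the propargyl source, because it couples at its CH2 carbon and not at the alkyne terminus.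
- Peroxidic compounds 20–31 are to be kept cold, shielded and never concentrated to dryness.

Step 1
Reactants: 1 pent-4-en-1-ol
Product: 2 triisopropyl(pent-4-en-1-yloxy)silane
Conditions: iPr3SiCl, imidazole, DMF, rt
Reagents that add atoms: chlorotriisopropylsilane, CC(C)[Si](Cl)(C(C)C)C(C)C
Why: Imidazole-promoted silyl ether formation on an unhindered primary alcohol gives a group that should survive every organometallic step up to the key step.

Step 2
Reactants: 2 triisopropyl(pent-4-en-1-yloxy)silane; 3 (R)-citronellal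
Product: 4 (3R)-3-methyl-10-[(triisopropylsilyl)oxy]dec-6-enal (E/Z mixture)
Conditions: second-generation Hoveyda–Grubbs catalyst (5 mol %), 2 (3 equiv), CH2Cl2, 40 °C
Reagents that add atoms: none
Why: Olefin cross-metathesis should exchange the isopropylidene end of citronellal for the alkylidene of the terminal alkene with loss of gaseous isobutene, leaving the aldehyde and the stereocentre (later C7, not on a reacting carbon) untouched.

Step 3
Reactants: 4 (3R)-3-methyl-10-[(triisopropylsilyl)oxy]dec-6-enal
Product: 5 (3R)-3-methyl-10-[(triisopropylsilyl)oxy]decanal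
Conditions: H2 (1 atm), Pd/C, EtOAc, rt
Reagents that add atoms: none
Why: Heterogeneous catalytic hydrogenation of the disubstituted alkene removes the E/Z mixture, and an aliphatic aldehyde and a silyl ether are not expected to be reduced under these mild conditions.

Step 4
Reactants: 5 (3R)-3-methyl-10-[(triisopropylsilyl)oxy]decanal
Product: 6 triisopropyl{[(8R)-8-methylundec-10-yn-1-yl]oxy}silane
Conditions: dimethyl (1-diazo-2-oxopropyl)phosphonate, K2CO3, MeOH, 0 °C → rt
Reagents that add atoms: dimethyl (1-diazo-2-oxopropyl)phosphonate, CC(=O)C(=[N+]=[N-])P(=O)(OC)OC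
Why: The Ohira–Bestmann (Seyferth–Gilbert) homologation turns the aldehyde into the terminal alkyne under carbonate conditions, and the stereocentre, being β to the carbonyl, cannot epimerise.

Step 5
Reactants: 6 triisopropyl{[(8R)-8-methylundec-10-yn-1-yl]oxy}silane
Product: 8 {[(8R)-10-bromo-8-methylundec-10-en-1-yl]oxy}triisopropylsilane, via bromoalkenylborane 7 (not isolated)
Conditions: B-bromo-9-BBN, CH2Cl2, 0 °C; then AcOH, 0 °C → rt
Reagents that add atoms: B-bromo-9-borabicyclo[3.3.1]nonane, BrB1C2CCCC1CCC2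
Why: Haloboration–protodeboronation places bromine on the internal alkyne carbon by syn addition of Br–B, and acetic acid then cleaves the vinyl C–B bond to leave the 2-bromo-1-alkene that will become C5 with its methylidene.

Step 6
Reactants: 8 {[(8R)-10-bromo-8-methylundec-10-en-1-yl]oxy}triisopropylsilane; 9 (3-bromoprop-1-yn-1-yl)trimethylsilane
Product: 11 triisopropyl{[(8R)-8-methyl-10-methylidene-13-(trimethylsilyl)tridec-12-yn-1-yl]oxy}silane, via alkenylmagnesium bromide 10 (not isolated)
Conditions: Mg, THF, 50 °C; then 9, CuBr·SMe2 (10 mol %), THF, −20 °C → rt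
Reagents that add atoms: none
Why: Grignard formation followed by copper-catalysed SN2 coupling with the propargylic bromide forms the C4–C5 bond, the trimethylsilyl group shielding the alkyne terminus so that the SN2′ (allene) pathway is disfavoured.

Step 7
Reactants: 11 triisopropyl{[(8R)-8-methyl-10-methylidene-13-(trimethylsilyl)tridec-12-yn-1-yl]oxy}silane
Product: 12 triisopropyl{[(8R)-8-methyl-10-methylidenetridec-12-yn-1-yl]oxy}silane
Conditions: K2CO3, MeOH, rt
Reagents that add atoms: none
Why: Carbonate-catalysed protodesilylation cleaves only the alkynyl C–Si bond, under conditions mild enough that the skipped enyne should not isomerise and the silyl ether stays on.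

Step 8
Reactants: 12 triisopropyl{[(8R)-8-methyl-10-methylidenetridec-12-yn-1-yl]oxy}silane
Product: 15 (2E,7R)-3,7-dimethyl-5-methylidene-14-[(triisopropylsilyl)oxy]tetradec-2-en-1-ol, via alkenyldimethylalane 13 (not isolated), via lithium alkenylalanate 14 (not isolated)
Conditions: AlMe3, Cp2ZrCl2 (25 mol %), CH2Cl2, 0 °C → rt; evaporation; n-BuLi, THF, −78 °C; (CH2O)n, −78 °C → rt; aq. HCl
Reagents that add atoms: trimethylaluminium, C[Al](C)C; paraformaldehyde (as formaldehyde), C=O
Why: Negishi zirconium-catalysed carboalumination adds methyl and aluminium syn across the terminal alkyne with aluminium at the terminus, and the derived alanate attacks formaldehyde with retention, which fixes the (E)-3-methyl allylic alcohol.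

Step 9
Reactants: 15 (2E,7R)-3,7-dimethyl-5-methylidene-14-[(triisopropylsilyl)oxy]tetradec-2-en-1-ol
Product: 16 [(2R,3R)-3-methyl-3-{(4R)-4-methyl-2-methylidene-11-[(triisopropylsilyl)oxy]undecyl}oxiran-2-yl]methanol
Conditions: Ti(OiPr)4 (10 mol %), D-(−)-diethyl tartrate (12 mol %), t-BuOOH, 4 Å MS, CH2Cl2, −20 °C
Reagents that add atoms: tert-butyl hydroperoxide, CC(C)(C)OO
Why: Sharpless asymmetric epoxidation touches only the allylic alcohol alkene, and D-(−)-tartrate is expected, by analogy with other (E)-3-methyl allylic alcohols, to give the (2R,3R)-epoxide, so C3 is set by the reagent.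

Step 10
Reactants: 16 [(2R,3R)-3-methyl-3-{(4R)-4-methyl-2-methylidene-11-[(triisopropylsilyl)oxy]undecyl}oxiran-2-yl]methanol
Product: 17 (3R,7R)-3,7-dimethyl-5-methylidene-14-[(triisopropylsilyl)oxy]tetradecane-1,3-diol
Conditions: NaAlH2(OCH2CH2OMe)2, THF, 0 °C → rt
Reagents that add atoms: none
Why: Hydroxyl-directed epoxide reduction delivers hydride from the alkoxy-bound aluminate to C2, so the C3–O bond and the C3 configuration are kept and the 1,3-diol results.

Step 11
Reactants: 17 (3R,7R)-3,7-dimethyl-5-methylidene-14-[(triisopropylsilyl)oxy]tetradecane-1,3-diol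
Product: 19 (2R)-2-methyl-2-{(4R)-4-methyl-2-methylidene-11-[(triisopropylsilyl)oxy]undecyl}oxetane, via primary monotosylate 18 (not isolated)
Conditions: n-BuLi (1 equiv), THF, 0 °C; TsCl (1 equiv); n-BuLi (1 equiv), 0 → 60 °C
Reagents that add atoms: none
Why: Selective sulfonylation of the primary alkoxide followed by intramolecular Williamson etherification (4-exo-tet) by the tertiary alkoxide closes the oxetane without breaking the C3–O bond, so C3 is retained.

Step 12
Reactants: 19 (2R)-2-methyl-2-{(4R)-4-methyl-2-methylidene-11-[(triisopropylsilyl)oxy]undecyl}oxetane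
Product: 20 (3S,7R)-3-hydroperoxy-3,7-dimethyl-5-methylidene-14-[(triisopropylsilyl)oxy]tetradecan-1-ol
Conditions: H2O2 (anhydrous, in Et2O), Me3SiOTf (cat.), Et2O, −78 → 0 °C
Reagents that add atoms: hydrogen peroxide, OO
Why: Lewis-acid-promoted perhydrolysis of a 2,2-disubstituted oxetane should direct H2O2 to the tertiary C3 in a tight-ion-pair, SN2-like opening with inversion, giving the (3S) hydroperoxide and freeing the C1 alcohol.

Step 13
Reactants: 20 (3S,7R)-3-hydroperoxy-3,7-dimethyl-5-methylidene-14-[(triisopropylsilyl)oxy]tetradecan-1-ol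
Product: 21 (3S,7R)-3-hydroperoxy-3,7-dimethyl-5-methylidene-14-[(triisopropylsilyl)oxy]tetradecyl acetate
Conditions: vinyl acetate, immobilised Candida antarctica lipase B, t-BuOMe, rt
Reagents that add atoms: vinyl acetate, C=COC(C)=O
Why: Lipase-catalysed transesterification should acylate the unhindered primary alcohol while the tertiary hydroperoxide is too hindered for the active site, and the neutral medium spares the O–O bond.

Step 14
Reactants: 21 (3S,7R)-3-hydroperoxy-3,7-dimethyl-5-methylidene-14-[(triisopropylsilyl)oxy]tetradecyl acetate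
Product: 22 (3S,7R)-3,7-dimethyl-5-methylidene-3-[(triethylsilyl)peroxy]-14-[(triisopropylsilyl)oxy]tetradecyl acetate
Conditions: Et3SiCl, imidazole, DMF, 0 °C
Reagents that add atoms: chlorotriethylsilane, CC[Si](Cl)(CC)CC
Why: Silylation of the only remaining O–H (silyl peroxide formation) masks the hydroperoxide against cobalt-induced decomposition and provides the leaving group for the ring closure.

Step 15
Reactants: 22 (3S,7R)-3,7-dimethyl-5-methylidene-3-[(triethylsilyl)peroxy]-14-[(triisopropylsilyl)oxy]tetradecyl acetate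
Product: 23 2-[(3R,5R)-3,5-dimethyl-5-{(2R)-2-methyl-9-[(triisopropylsilyl)oxy]nonyl}-1,2-dioxolan-3-yl]ethyl acetate
Conditions: Co(salen) (divalent cobalt, 5 mol %), N-fluoro-2,4,6-trimethylpyridinium tetrafluoroborate, PhSiH3, PhCF3, 0 °C → rt, argon
Reagents that add atoms: none
Why: Proposed new method: the trivalent cobalt hydride formed from Co(salen), the N-fluoropyridinium oxidant and PhSiH3 should transfer a hydrogen atom to the terminal carbon of the C5 methylidene, creating the C5 methyl and a tertiary C5 radical that, after capture by cobalt and one-electron oxidation, becomes a tetravalent alkylcobalt species acting as a C5 cation equivalent; the silylated peroxy oxygen on C3 attacks it and the triethylsilyl group leaves as its fluoride, forming C5–O. The closest known reaction type is the cobalt-hydride MHAT radical–polar crossover hydroalkoxylation of unactivated alkenes by hydroxyl or silyl ether oxygen, in which a silyl peroxide has not served as the nucleophile. The 1,2-dioxolane (O1, O2, C3, C4, C5) closes in a 5-exo Markovnikov mode with respect to the alkene. The new C5 centre is controlled by the resident C3 centre across the forming ring, closure being expected on the face that puts the C6 chain trans to the acetoxyethyl arm, and either enantiomer of a cyclohexanediamine-derived salen ligand can be tried to reinforce this. The step needs hydrogen-atom transfer at the only alkene present, survival of the O–O bond in a reducing medium and no rival oxygen nucleophile: silyl peroxides are known to persist in cobalt/silane mixtures, and the C1 oxygen is an acetate that cannot close the six-membered oxane.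

Step 16
Reactants: 23 2-[(3R,5R)-3,5-dimethyl-5-{(2R)-2-methyl-9-[(triisopropylsilyl)oxy]nonyl}-1,2-dioxolan-3-yl]ethyl acetate
Product: 24 2-{(3R,5R)-5-[(2R)-9-hydroxy-2-methylnonyl]-3,5-dimethyl-1,2-dioxolan-3-yl}ethyl acetate
Conditions: HF·pyridine, pyridine, THF, 0 °C → rt
Reagents that add atoms: none
Why: Fluoride-mediated cleavage of the primary silyl ether under buffered, weakly acidic conditions should leave the acetate and the fully substituted dialkyl peroxide intact.

Step 17
Reactants: 24 2-{(3R,5R)-5-[(2R)-9-hydroxy-2-methylnonyl]-3,5-dimethyl-1,2-dioxolan-3-yl}ethyl acetate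
Product: 25 2-{(3R,5R)-3,5-dimethyl-5-[(2R)-2-methyl-9-oxononyl]-1,2-dioxolan-3-yl}ethyl acetate
Conditions: Dess–Martin periodinane, NaHCO3, CH2Cl2, rt
Reagents that add atoms: none
Why: Dess–Martin oxidation takes the primary alcohol to the C14 aldehyde under neutral buffered conditions that do not attack the peroxide.

Step 18
Reactants: 25 2-{(3R,5R)-3,5-dimethyl-5-[(2R)-2-methyl-9-oxononyl]-1,2-dioxolan-3-yl}ethyl acetate; 26 diethyl [(2E)-3-phenylprop-2-en-1-yl]phosphonate
Product: 28 2-{(3R,5R)-3,5-dimethyl-5-[(2R,9E,11E)-2-methyl-12-phenyldodeca-9,11-dien-1-yl]-1,2-dioxolan-3-yl}ethyl acetate, via lithiated phosphonate 27 (not isolated)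
Conditions: 26, LiN(SiMe3)2, THF, −78 °C; then 25, −78 °C → rt
Reagents that add atoms: none
Why: Horner–Wadsworth–Emmons olefination with the lithiated allylic phosphonate forms C14=C15 with the usual E preference while the cinnamyl E geometry comes in with the reagent, and addition to the aldehyde at low temperature should outrun attack on the acetate.

Step 19
Reactants: 28 2-{(3R,5R)-3,5-dimethyl-5-[(2R,9E,11E)-2-methyl-12-phenyldodeca-9,11-dien-1-yl]-1,2-dioxolan-3-yl}ethyl acetate
Product: 29 2-{(3R,5R)-3,5-dimethyl-5-[(2R,9E,11E)-2-methyl-12-phenyldodeca-9,11-dien-1-yl]-1,2-dioxolan-3-yl}ethan-1-ol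
Conditions: K2CO3, MeOH, 0 °C → rt
Reagents that add atoms: none
Why: Carbonate-catalysed transesterification removes the acetate, and the dioxolane, having no hydrogen on its peroxide carbons, cannot undergo Kornblum–DeLaMare fragmentation under this mild base.

Step 20
Reactants: 29 2-{(3R,5R)-3,5-dimethyl-5-[(2R,9E,11E)-2-methyl-12-phenyldodeca-9,11-dien-1-yl]-1,2-dioxolan-3-yl}ethan-1-ol
Product: 31 2-{(3S,5R)-3,5-dimethyl-5-[(2R,9E,11E)-2-methyl-12-phenyldodeca-9,11-dien-1-yl]-1,2-dioxolan-3-yl}acetic acid, via β-peroxy aldehyde 30 (not isolated)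
Conditions: TEMPO (cat.), PhI(OAc)2, MeCN/aq. pH 7 buffer, rt
Reagents that add atoms: water, O
Why: Oxoammonium-mediated (TEMPO/PhI(OAc)2) oxidation takes the primary alcohol to the aldehyde and, through its hydrate, to the carboxylic acid in a buffered medium that avoids base at the β-peroxy carbonyl stage and should leave the diene alone.

Compound list
1 | pent-4-en-1-ol | C=CCCCO | starting material
2 | triisopropyl(pent-4-en-1-yloxy)silane | C=CCCCO[Si](C(C)C)(C(C)C)C(C)C | intermediate
3 | (R)-citronellal, (3R)-3,7-dimethyloct-6-enal | C[C@H](CCC=C(C)C)CC=O | starting material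
4 | (3R)-3-methyl-10-[(triisopropylsilyl)oxy]dec-6-enal (E/Z mixture) | C[C@H](CCC=CCCCO[Si](C(C)C)(C(C)C)C(C)C)CC=O | intermediate
5 | (3R)-3-methyl-10-[(triisopropylsilyl)oxy]decanal | C[C@H](CCCCCCCO[Si](C(C)C)(C(C)C)C(C)C)CC=O | intermediate
6 | triisopropyl{[(8R)-8-methylundec-10-yn-1-yl]oxy}silane | C[C@H](CCCCCCCO[Si](C(C)C)(C(C)C)C(C)C)CC#C | intermediate
7 | 9-{(1Z,4R)-2-bromo-4-methyl-11-[(triisopropylsilyl)oxy]undec-1-en-1-yl}-9-borabicyclo[3.3.1]nonane | C[C@H](CCCCCCCO[Si](C(C)C)(C(C)C)C(C)C)C/C(Br)=C/B1C2CCCC1CCC2 | intermediate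
8 | {[(8R)-10-bromo-8-methylundec-10-en-1-yl]oxy}triisopropylsilane | C[C@H](CCCCCCCO[Si](C(C)C)(C(C)C)C(C)C)CC(Br)=C | intermediate
9 | (3-bromoprop-1-yn-1-yl)trimethylsilane | C[Si](C)(C)C#CCBr | starting material
10 | bromo{(4R)-4-methyl-11-[(triisopropylsilyl)oxy]undec-1-en-2-yl}magnesium | C[C@H](CCCCCCCO[Si](C(C)C)(C(C)C)C(C)C)CC(=C)[Mg]Br | intermediate
11 | triisopropyl{[(8R)-8-methyl-10-methylidene-13-(trimethylsilyl)tridec-12-yn-1-yl]oxy}silane | C[C@H](CCCCCCCO[Si](C(C)C)(C(C)C)C(C)C)CC(=C)CC#C[Si](C)(C)C | intermediate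
12 | triisopropyl{[(8R)-8-methyl-10-methylidenetridec-12-yn-1-yl]oxy}silane | C[C@H](CCCCCCCO[Si](C(C)C)(C(C)C)C(C)C)CC(=C)CC#C | intermediate
13 | {(1E,6R)-2,6-dimethyl-4-methylidene-13-[(triisopropylsilyl)oxy]tridec-1-en-1-yl}dimethylalumane | C[C@H](CCCCCCCO[Si](C(C)C)(C(C)C)C(C)C)CC(=C)C/C(C)=C/[Al](C)C | intermediate
14 | lithium butyl{(1E,6R)-2,6-dimethyl-4-methylidene-13-[(triisopropylsilyl)oxy]tridec-1-en-1-yl}dimethylaluminate | [Li+].C[C@H](CCCCCCCO[Si](C(C)C)(C(C)C)C(C)C)CC(=C)C/C(C)=C/[Al-](C)(C)CCCC | intermediate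
15 | (2E,7R)-3,7-dimethyl-5-methylidene-14-[(triisopropylsilyl)oxy]tetradec-2-en-1-ol | C[C@H](CCCCCCCO[Si](C(C)C)(C(C)C)C(C)C)CC(=C)C/C(C)=C/CO | intermediate
16 | [(2R,3R)-3-methyl-3-{(4R)-4-methyl-2-methylidene-11-[(triisopropylsilyl)oxy]undecyl}oxiran-2-yl]methanol | C[C@H](CCCCCCCO[Si](C(C)C)(C(C)C)C(C)C)CC(=C)C[C@@]1(C)O[C@@H]1CO | intermediate
17 | (3R,7R)-3,7-dimethyl-5-methylidene-14-[(triisopropylsilyl)oxy]tetradecane-1,3-diol | C[C@H](CCCCCCCO[Si](C(C)C)(C(C)C)C(C)C)CC(=C)C[C@](C)(CCO)O | intermediate
18 | (3R,7R)-3-hydroxy-3,7-dimethyl-5-methylidene-14-[(triisopropylsilyl)oxy]tetradecyl 4-methylbenzenesulfonate | C[C@H](CCCCCCCO[Si](C(C)C)(C(C)C)C(C)C)CC(=C)C[C@](C)(CCOS(=O)(=O)c1ccc(C)cc1)O | intermediate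
19 | (2R)-2-methyl-2-{(4R)-4-methyl-2-methylidene-11-[(triisopropylsilyl)oxy]undecyl}oxetane | C[C@H](CCCCCCCO[Si](C(C)C)(C(C)C)C(C)C)CC(=C)C[C@]1(C)CCO1 | intermediate
20 | (3S,7R)-3-hydroperoxy-3,7-dimethyl-5-methylidene-14-[(triisopropylsilyl)oxy]tetradecan-1-ol | C[C@H](CCCCCCCO[Si](C(C)C)(C(C)C)C(C)C)CC(=C)C[C@@](C)(CCO)OO | intermediate
21 | (3S,7R)-3-hydroperoxy-3,7-dimethyl-5-methylidene-14-[(triisopropylsilyl)oxy]tetradecyl acetate | C[C@H](CCCCCCCO[Si](C(C)C)(C(C)C)C(C)C)CC(=C)C[C@@](C)(CCOC(C)=O)OO | intermediate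
22 | (3S,7R)-3,7-dimethyl-5-methylidene-3-[(triethylsilyl)peroxy]-14-[(triisopropylsilyl)oxy]tetradecyl acetate | C[C@H](CCCCCCCO[Si](C(C)C)(C(C)C)C(C)C)CC(=C)C[C@@](C)(CCOC(C)=O)OO[Si](CC)(CC)CC | intermediate
23 | 2-[(3R,5R)-3,5-dimethyl-5-{(2R)-2-methyl-9-[(triisopropylsilyl)oxy]nonyl}-1,2-dioxolan-3-yl]ethyl acetate | C[C@H](CCCCCCCO[Si](C(C)C)(C(C)C)C(C)C)C[C@]1(C)C[C@@](C)(CCOC(C)=O)OO1 | intermediate
24 | 2-{(3R,5R)-5-[(2R)-9-hydroxy-2-methylnonyl]-3,5-dimethyl-1,2-dioxolan-3-yl}ethyl acetate | C[C@H](CCCCCCCO)C[C@]1(C)C[C@@](C)(CCOC(C)=O)OO1 | intermediate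
25 | 2-{(3R,5R)-3,5-dimethyl-5-[(2R)-2-methyl-9-oxononyl]-1,2-dioxolan-3-yl}ethyl acetate | C[C@H](CCCCCCC=O)C[C@]1(C)C[C@@](C)(CCOC(C)=O)OO1 | intermediate
26 | diethyl [(2E)-3-phenylprop-2-en-1-yl]phosphonate (diethyl cinnamylphosphonate) | CCOP(=O)(OCC)C/C=C/c1ccccc1 | starting material
27 | lithium (2E)-1-(diethoxyphosphoryl)-3-phenylprop-2-en-1-ide | [Li+].CCOP(=O)(OCC)[CH-]/C=C/c1ccccc1 | intermediate
28 | 2-{(3R,5R)-3,5-dimethyl-5-[(2R,9E,11E)-2-methyl-12-phenyldodeca-9,11-dien-1-yl]-1,2-dioxolan-3-yl}ethyl acetate | C[C@H](CCCCCC/C=C/C=C/c1ccccc1)C[C@]1(C)C[C@@](C)(CCOC(C)=O)OO1 | intermediate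
29 | 2-{(3R,5R)-3,5-dimethyl-5-[(2R,9E,11E)-2-methyl-12-phenyldodeca-9,11-dien-1-yl]-1,2-dioxolan-3-yl}ethan-1-ol | C[C@H](CCCCCC/C=C/C=C/c1ccccc1)C[C@]1(C)C[C@@](C)(CCO)OO1 | intermediate
30 | 2-{(3S,5R)-3,5-dimethyl-5-[(2R,9E,11E)-2-methyl-12-phenyldodeca-9,11-dien-1-yl]-1,2-dioxolan-3-yl}acetaldehyde | C[C@H](CCCCCC/C=C/C=C/c1ccccc1)C[C@]1(C)C[C@@](C)(CC=O)OO1 | intermediate
31 | 2-{(3S,5R)-3,5-dimethyl-5-[(2R,9E,11E)-2-methyl-12-phenyldodeca-9,11-dien-1-yl]-1,2-dioxolan-3-yl}acetic acid | C[C@H](CCCCCC/C=C/C=C/c1ccccc1)C[C@]1(C)C[C@@](C)(CC(=O)O)OO1 | target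

Total step count: 20.
Longest linear sequence: 20 steps (pent-4-en-1-ol to the target; 19 steps counted from (R)-citronellal).

Steps most likely to fail

Step 15 (proposed new method). The process at risk is the hand-over from radical to polar chemistry next to a peroxide. The O–O bond may be reduced or homolysed by low-valent cobalt. The C5 radical may attack the O–O bond itself. The weakly basic silylperoxy oxygen may be too slow, so that fluoride capture or elimination at C5 takes over. Facial selectivity at C5 may also be poor. The fallback uses known chemistry and sets out from hydroperoxide 21. Cycloperoxymercuration with Hg(OAc)2 in CH2Cl2 should close the same ring in the 5-exo mode and give the (acetoxymercurio)methyl dioxolane F1 as a pair of C5 epimers. Hydride demercuration (NaBH4, aqueous NaOH, 0 °C) would then replace mercury by hydrogen and so create the C5 methyl. After chromatographic separation of the C5 epimers the material comes back to the route at 23.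

Step 12. The process at risk is ionisation at C3 running ahead of peroxide delivery. That would erode the inversion, allow elimination toward C2 or C4, let the C5 methylidene intercept the C3 cation, or permit acid-promoted hydroperoxidation of the methylidene. The fallback sets out from oxetane 19 and reverses the order in which the two C–O bonds of the ring are made. A Mukaiyama–Isayama peroxidation (Co(acac)2, O2, Et3SiH, EtOH/ClCH2CH2Cl) would place the peroxide on C5 and create the C5 methyl, giving the silylperoxy oxetane F2 as both C5 epimers. Methanolysis (K2CO3, MeOH) would free the hydroperoxy oxetane F3. Its Lewis-acid-promoted intramolecular 5-exo opening of the oxetane at C3, with inversion, should give the hydroxyethyl dioxolane F4. Only C3 is secured in this way, so the C5 epimers must be separated. Acetylation (Ac2O, pyridine) then returns to the route at 23, bypassing compounds 20–22 and step 15.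

Step 13. The process at risk is chemoselective acyl transfer: the enzyme may be sluggish on this lipophilic substrate, may be deactivated by the hydroperoxide, or acyl transfer to the peroxy oxygen may intrude. The fallback sets out from 20 and inverts the order of protection. Selective deprotonation of the more acidic hydroperoxide (KN(SiMe3)2, 1 equiv, THF, −78 °C) and trapping with Et3SiCl should give the silylperoxy alcohol F5. Ordinary acetylation (Ac2O, pyridine, DMAP) then returns to the route at 22.

Further compounds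
F1 | step 15 | 2-[(3R)-5-[(acetoxymercurio)methyl]-3-methyl-5-{(2R)-2-methyl-9-[(triisopropylsilyl)oxy]nonyl}-1,2-dioxolan-3-yl]ethyl acetate (C5 epimers; the epimer leading to 23 is drawn) | C[C@H](CCCCCCCO[Si](C(C)C)(C(C)C)C(C)C)C[C@]1(C[Hg]OC(C)=O)C[C@@](C)(CCOC(C)=O)OO1
F2 | step 12 | (2S)-2-methyl-2-{(4R)-2,4-dimethyl-2-[(triethylsilyl)peroxy]-11-[(triisopropylsilyl)oxy]undecyl}oxetane (epimers at the peroxide carbon; the epimer leading to 23 is drawn) | C[C@H](CCCCCCCO[Si](C(C)C)(C(C)C)C(C)C)C[C@@](C)(OO[Si](CC)(CC)CC)C[C@]1(C)CCO1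
F3 | step 12 | (2S)-2-{(4R)-2-hydroperoxy-2,4-dimethyl-11-[(triisopropylsilyl)oxy]undecyl}-2-methyloxetane (epimers at the peroxide carbon; the epimer leading to 23 is drawn) | C[C@H](CCCCCCCO[Si](C(C)C)(C(C)C)C(C)C)C[C@@](C)(OO)C[C@]1(C)CCO1
F4 | step 12 | 2-[(3R,5R)-3,5-dimethyl-5-{(2R)-2-methyl-9-[(triisopropylsilyl)oxy]nonyl}-1,2-dioxolan-3-yl]ethan-1-ol | C[C@H](CCCCCCCO[Si](C(C)C)(C(C)C)C(C)C)C[C@]1(C)C[C@@](C)(CCO)OO1
F5 | step 13 | (3S,7R)-3,7-dimethyl-5-methylidene-3-[(triethylsilyl)peroxy]-14-[(triisopropylsilyl)oxy]tetradecan-1-ol | C[C@H](CCCCCCCO[Si](C(C)C)(C(C)C)C(C)C)CC(=C)C[C@@](C)(CCO)OO[Si](CC)(CC)CC
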